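0.311 is the number I carry through these flasks: the crossing ratio, my reading of the value of c(first product)/c(starting material) at which first product is used up as fast as it is made.

all flasks: starting material 0.060 M

|  | partner | remark | time |
|---|---|---|---|
| noon | 0.13 M | run made earlier |  |
| winter | 0.14 M | run made earlier |  |
| ochre | 0.180 M |  | 12 h |
| teal | 0.120 M |  | 50 h |

| run | time / h | first product / % | bis adduct / % |
|---|---|---|---|
| noon | 0.500 | 0.8 | 0 |
| noon | 1.50 | 1.8 | 0 |
| noon | 3.00 | 3.7 | 0.9 |
| noon | 4.00 | 4.6 | 0.5 |
| noon | 6.00 | 7.2 | 0.8 |
| winter | 1.33 | 1.4 | 0 |
| winter | 2.50 | 4.0 | 0.6 |
| winter | 4.00 | 5.8 | 0.1 |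
| winter | 5.00 | 6.0 | 0.9 |
| winter | 6.00 | 8.3 | 1.9 |

(each reading ± 0.5 percentage points)

- what was read earlier has a scatter of 0.5 percentage points, one standard deviation

- the winner by share of first product in all that became first product or bis adduct; "neither" if no more than 2 percentage points parts them (ochre / teal / neither)
- share of first product in all that became first product or bis adduct, ochre
- share of first product in all that became first product or bis adduct, teal

I read the ratio from the last readings of both runs, in a two-step picture. Conversion x, meaning first product plus bis adduct, climbs on average at 0.0152 h⁻¹ at a mean partner of 0.135 M. Bis adduct starts flat and then grows as half of κ times x squared, so the selectivity factor κ reads 3.21. That is only a reading, because the bis values lie near their scatter of 0.5 percentage points. Partner enters both making and use of first product, so it cancels, and the crossing stands at one over κ.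

Now I draw the curve against exposure, the rate constant times partner times time. First product rises along that slope, bends, and goes flat at an exposure of 0.527, at a level of 18.4%. With partner held at its charge, the crossing comes at 26.1 h in ochre, later than its stop at 12 h. In teal the same estimate gives 39.1 h, shorter than its stop at 50 h, but that estimate is for a partner that does not fall, and teal's partner falls as it reacts. The exposures 0.243 and 0.674 give me shares of 68.4% for ochre and 36.4% for teal, so I choose ochre.

The forecast also chooses ochre, but with 96% for ochre and 90% for teal. It takes κ as 0.34 and notes that “the bis readings are close to their scatter”. We part on κ, and so on both shares.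

The flasks give ochre as winner, with 73.7% for ochre and 54.6% for teal.

    starting material + partner → first product (k = 0.110 M⁻¹ h⁻¹)
    starting material + partner → other mono adduct (k = 0.0180 M⁻¹ h⁻¹)
    partner + first product → bis adduct (k = 0.280 M⁻¹ h⁻¹)
    partner + other mono adduct → bis adduct (k = 0.250 M⁻¹ h⁻¹)
    partner → decomposed reagent (k = 0.0100 h⁻¹)

Teal's share stands low because of the reaction of partner with first product: with that step taken away, teal gives 93.9% instead of 54.6%. At 50.0 h teal holds a ratio of 0.325, next to my read crossing ratio of 0.311, and first product there is still made 1.21 times faster than it is used up. Ochre at 12.0 h holds 0.185, below that reading. The neighbour of teal charged with 0.48 M of partner reaches 0.662, above my reading of 0.311, and its share is 9.74%.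

The data stem from a simulated flask with made-up constants; noise was put on by code.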